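**Retrosynthetic overview**
1. Target 19 ⇐ tetra-MOM diketone 18 ⇐ diarylalkyne 17 (alkyne oxidation) ⇐ C8 iodide 14 + arylacetylene 16 (Sonogashira coupling, C8–C bond).
2. Feature: ring A carries O1 on C8a and the glyoxyloyl carbon on the neighbouring C8. An aryne across C8–C8a gives this ortho pair when a tethered oxygen adds at C8a and an electrophile is taken up at C8, so 14 ⇐ fluoro alcohol 10 (O1–C8a bond and C8–I in one operation).
3. 10 ⇐ ketone 9 (asymmetric transfer hydrogenation sets C2) ⇐ chalcone 8 ⇐ aldehyde 4 + ketone 6 (aldol condensation); 4 ⇐ 5-fluororesorcinol by electrophilic formylation.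
4. Ring order: the two benzene rings (rings A and B) are bought; the pyran ring (ring C) is the only ring formed, in step 7.

Key step: step 7

Remark on the chemistry: the target is taken as the open 1,2-diketone drawn, not its cyclic hemiketal. C2 is the only stereocentre and is (S) (O1 > aryl > C3 > H); the carbinol carbon of the open-chain alcohol 10 has the same descriptor, because its substituents keep their priority order on ring closure.

**Route**

Step 1
Reactants: 1 5-fluororesorcinol
Product: 3 2-fluoro-4,6-dihydroxybenzaldehyde, via iminium chloride 2 (not isolated)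
Conditions: POCl3, DMF, MeCN, −15 °C to rt; then H2O, 50 °C
Reagents that add atoms: N,N-dimethylformamide, CN(C)C=O; water, O
Why: Vilsmeier–Haack formylation, in which the chloroiminium electrophile attacks the resorcinol para to one hydroxyl and ortho to the other (the carbon between OH and F, not the hindered carbon between the two hydroxyls) and water hydrolyses the aryl iminium salt 2 to the aldehyde.

Step 2
Reactants: 3 2-fluoro-4,6-dihydroxybenzaldehyde
Product: 4 2-fluoro-4,6-bis(methoxymethoxy)benzaldehyde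
Conditions: MOMCl (3 equiv), iPr2NEt (4 equiv), CH2Cl2, 0 °C to reflux
Reagents that add atoms: chloromethyl methyl ether, COCCl
Why: MOM ether formation (O-alkylation of the phenols by an α-chloro ether), with excess reagent and warming to protect the hydroxyl that is hydrogen-bonded to the formyl group.

Step 3
Reactants: 5 4-hydroxyacetophenone
Product: 6 1-[4-(methoxymethoxy)phenyl]ethan-1-one
Conditions: MOMCl, iPr2NEt, CH2Cl2, 0 °C to rt
Reagents that add atoms: chloromethyl methyl ether, COCCl
Why: MOM ether formation on a para-acyl phenol, which is acidic enough for an amine base.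

Step 4
Reactants: 4 2-fluoro-4,6-bis(methoxymethoxy)benzaldehyde; 6 1-[4-(methoxymethoxy)phenyl]ethan-1-one
Product: 8 (E)-3-[2-fluoro-4,6-bis(methoxymethoxy)phenyl]-1-[4-(methoxymethoxy)phenyl]prop-2-en-1-one, via aldol adduct 7 (not isolated)
Conditions: KOH (aq.), EtOH, 0 °C to rt
Reagents that add atoms: none
Why: Claisen–Schmidt (crossed aldol) condensation, in which the ketone enolate adds to the aldehyde that has no α-hydrogen and E1cB loss of water from the aldol 7 gives the (E)-enone; the fluoride on this electron-rich ring should not be displaced at room temperature.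

Step 5
Reactants: 8 (E)-3-[2-fluoro-4,6-bis(methoxymethoxy)phenyl]-1-[4-(methoxymethoxy)phenyl]prop-2-en-1-one
Product: 9 3-[2-fluoro-4,6-bis(methoxymethoxy)phenyl]-1-[4-(methoxymethoxy)phenyl]propan-1-one
Conditions: H2 (1 atm), Pd/C, Ph2S (cat.), EtOAc, rt
Reagents that add atoms: none
Why: Heterogeneous hydrogenation of the conjugated alkene, with diphenyl sulfide tempering Pd/C so that the aryl ketone, the C–F bond and the MOM ethers are left alone.

Step 6
Reactants: 9 3-[2-fluoro-4,6-bis(methoxymethoxy)phenyl]-1-[4-(methoxymethoxy)phenyl]propan-1-one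
Product: 10 (S)-3-[2-fluoro-4,6-bis(methoxymethoxy)phenyl]-1-[4-(methoxymethoxy)phenyl]propan-1-ol
Conditions: RuCl(p-cymene)[(S,S)-TsDPEN] (1 mol%), HCO2H/Et3N (5:2), CH2Cl2, 30 °C
Reagents that add atoms: none
Why: Noyori asymmetric transfer hydrogenation, in which the (S,S)-TsDPEN ruthenium hydride reduces the aryl alkyl ketone in the same sense as acetophenone (aryl group held by the CH–π contact to the cymene ligand), which should give the (S)-carbinol, and formate makes the reduction irreversible.

Step 7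
Reactants: 10 (S)-3-[2-fluoro-4,6-bis(methoxymethoxy)phenyl]-1-[4-(methoxymethoxy)phenyl]propan-1-ol
Product: 14 (2S)-8-iodo-5,7-bis(methoxymethoxy)-2-[4-(methoxymethoxy)phenyl]chroman, via dilithio species 11 (not isolated), via aryne alkoxide 12 (not isolated), via 8-lithiochroman 13 (not isolated)
Conditions: LiTMP (2.5 equiv, from TMPH and n-BuLi), THF, −78 °C to −20 °C; then I2 (3 equiv), −78 °C to rt
Reagents that add atoms: iodine, II
Why: LiTMP first forms the lithium alkoxide and then removes the ring proton between fluorine and the neighbouring MOM ether (the future C8–H) to give 11; on warming, 11 loses LiF to the aryne 12, whose tethered alkoxide adds to the former C–F carbon and leaves the aryllithium 13, which iodine converts into 14. The closest known reaction type is the ring closure of a side-chain alkoxide onto an aryne generated from an ortho-lithiated aryl fluoride, followed by electrophilic quench of the new aryllithium. The pyran ring closes in a 6-exo-dig manner, the oxygen attacking the proximal aryne carbon (future C8a) in the plane of the ring; attack at the distal carbon cannot be reached by the tether and is also the electronically disfavoured sense for a 3-alkoxyaryne. No stereocentre is formed and the carbinol C–O bond is never broken, so the (S) configuration set in step 6 should be carried into C2 unchanged. The step needs metalation next to fluorine and not between the two MOM ethers: an amide base responds to C–H acidity, which fluorine raises more than an acetal oxygen does, and since TMPH can shuttle protons between the two aryllithiums while only the fluorine-flanked one can lose LiF, the mixture should drain through the aryne. LiTMP is too hindered to add to the aryne in competition with the intramolecular alkoxide, and the C8 anion, held between O1 and the C7 MOM oxygen, should persist until the iodine quench.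

Step 8
Reactants: 15 4-ethynylphenol
Product: 16 1-ethynyl-4-(methoxymethoxy)benzene
Conditions: MOMCl, iPr2NEt, CH2Cl2, 0 °C to rt
Reagents that add atoms: chloromethyl methyl ether, COCCl
Why: MOM ether formation on the phenol under conditions too weakly basic to touch the terminal alkyne.

Step 9
Reactants: 14 (2S)-8-iodo-5,7-bis(methoxymethoxy)-2-[4-(methoxymethoxy)phenyl]chroman; 16 1-ethynyl-4-(methoxymethoxy)benzene
Product: 17 (2S)-5,7-bis(methoxymethoxy)-2-[4-(methoxymethoxy)phenyl]-8-{[4-(methoxymethoxy)phenyl]ethynyl}chroman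
Conditions: Pd(PPh3)2Cl2 (5 mol%), CuI (10 mol%), Et3N, DMF, 60 °C
Reagents that add atoms: none
Why: Sonogashira coupling, in which zerovalent palladium inserts into the C8–I bond, the copper acetylide of 16 transmetalates and reductive elimination forms the C8–C(sp) bond; aryl iodides flanked by two oxygen substituents are known to couple under such conditions.

Step 10
Reactants: 17 (2S)-5,7-bis(methoxymethoxy)-2-[4-(methoxymethoxy)phenyl]-8-{[4-(methoxymethoxy)phenyl]ethynyl}chroman
Product: 18 1-[(2S)-5,7-bis(methoxymethoxy)-2-[4-(methoxymethoxy)phenyl]chroman-8-yl]-2-[4-(methoxymethoxy)phenyl]ethane-1,2-dione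
Conditions: PdCl2 (10 mol%), DMSO, 120 °C
Reagents that add atoms: dimethyl sulfoxide, CS(C)=O
Why: Palladium-catalysed oxidation of a diarylalkyne to a 1,2-diketone (Wacker-type oxypalladation in which DMSO supplies both oxygens and leaves as Me2S), for which electron-rich diarylalkynes are the favourable substrate class.

Step 11
Reactants: 18 1-[(2S)-5,7-bis(methoxymethoxy)-2-[4-(methoxymethoxy)phenyl]chroman-8-yl]-2-[4-(methoxymethoxy)phenyl]ethane-1,2-dione
Product: 19 1-[(2S)-5,7-dihydroxy-2-(4-hydroxyphenyl)chroman-8-yl]-2-(4-hydroxyphenyl)ethane-1,2-dione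
Conditions: HCl (3 M aq.), MeOH–THF, 40 °C
Reagents that add atoms: none
Why: Acid-catalysed acetal exchange of the four MOM ethers with methanol (the formaldehyde unit leaves as dimethoxymethane); dilute acid at 40 °C should not ionise the O1–C2 bond, so C2 should stay (S).

**Compound list**
1 | 5-fluororesorcinol (5-fluorobenzene-1,3-diol) | Oc1cc(O)cc(F)c1 | starting material
2 | [(2-fluoro-4,6-dihydroxyphenyl)methylidene]dimethylammonium chloride | C[N+](C)=Cc1c(F)cc(O)cc1O.[Cl-] | intermediate
3 | 2-fluoro-4,6-dihydroxybenzaldehyde | O=Cc1c(F)cc(O)cc1O | intermediate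
4 | 2-fluoro-4,6-bis(methoxymethoxy)benzaldehyde | O=Cc1c(F)cc(OCOC)cc1OCOC | intermediate
5 | 4-hydroxyacetophenone | CC(=O)c1ccc(O)cc1 | starting material
6 | 1-[4-(methoxymethoxy)phenyl]ethan-1-one | CC(=O)c1ccc(OCOC)cc1 | intermediate
7 | 3-[2-fluoro-4,6-bis(methoxymethoxy)phenyl]-3-hydroxy-1-[4-(methoxymethoxy)phenyl]propan-1-one (racemic aldol) | COCOc1ccc(cc1)C(=O)CC(O)c1c(F)cc(OCOC)cc1OCOC | intermediate
8 | (E)-3-[2-fluoro-4,6-bis(methoxymethoxy)phenyl]-1-[4-(methoxymethoxy)phenyl]prop-2-en-1-one | COCOc1ccc(cc1)C(=O)/C=C/c1c(F)cc(OCOC)cc1OCOC | intermediate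
9 | 3-[2-fluoro-4,6-bis(methoxymethoxy)phenyl]-1-[4-(methoxymethoxy)phenyl]propan-1-one | COCOc1ccc(cc1)C(=O)CCc1c(F)cc(OCOC)cc1OCOC | intermediate
10 | (S)-3-[2-fluoro-4,6-bis(methoxymethoxy)phenyl]-1-[4-(methoxymethoxy)phenyl]propan-1-ol | O[C@H](c1ccc(OCOC)cc1)CCc1c(F)cc(OCOC)cc1OCOC | intermediate
11 | lithium (S)-3-[2-fluoro-3-lithio-4,6-bis(methoxymethoxy)phenyl]-1-[4-(methoxymethoxy)phenyl]propan-1-olate | [Li]O[C@H](c1ccc(OCOC)cc1)CCc1c(F)c([Li])c(OCOC)cc1OCOC | intermediate
12 | lithium (S)-3-[2,3-didehydro-4,6-bis(methoxymethoxy)phenyl]-1-[4-(methoxymethoxy)phenyl]propan-1-olate (aryne) | [Li]O[C@H](c1ccc(OCOC)cc1)CCC1=C(OCOC)C=C(OCOC)C#C1 | intermediate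
13 | [(2S)-5,7-bis(methoxymethoxy)-2-[4-(methoxymethoxy)phenyl]chroman-8-yl]lithium | COCOc1cc(OCOC)c2c(c1[Li])O[C@H](c1ccc(OCOC)cc1)CC2 | intermediate
14 | (2S)-8-iodo-5,7-bis(methoxymethoxy)-2-[4-(methoxymethoxy)phenyl]chroman | COCOc1cc(OCOC)c2c(c1I)O[C@H](c1ccc(OCOC)cc1)CC2 | intermediate
15 | 4-ethynylphenol | C#Cc1ccc(O)cc1 | starting material
16 | 1-ethynyl-4-(methoxymethoxy)benzene | C#Cc1ccc(OCOC)cc1 | intermediate
17 | (2S)-5,7-bis(methoxymethoxy)-2-[4-(methoxymethoxy)phenyl]-8-{[4-(methoxymethoxy)phenyl]ethynyl}chroman | COCOc1ccc(cc1)C#Cc1c(OCOC)cc(OCOC)c2c1O[C@H](c1ccc(OCOC)cc1)CC2 | intermediate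
18 | 1-[(2S)-5,7-bis(methoxymethoxy)-2-[4-(methoxymethoxy)phenyl]chroman-8-yl]-2-[4-(methoxymethoxy)phenyl]ethane-1,2-dione | COCOc1ccc(cc1)C(=O)C(=O)c1c(OCOC)cc(OCOC)c2c1O[C@H](c1ccc(OCOC)cc1)CC2 | intermediate
19 | 1-[(2S)-5,7-dihydroxy-2-(4-hydroxyphenyl)chroman-8-yl]-2-(4-hydroxyphenyl)ethane-1,2-dione (CNP0332855.1) | O=C(C(=O)c1c(O)cc(O)c2c1O[C@H](c1ccc(O)cc1)CC2)c1ccc(O)cc1 | target

**Step count**
Total: 11 steps. Longest linear sequence: 9 steps (1, 2, 4, 5, 6, 7, 9, 10, 11).

**Steps most likely to fail**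

Step 7. The metalation may take place at the C–H between the two MOM ethers and not next to fluorine, so that no aryne forms and iodine ends up on the uncyclised alcohol. The C8 anion may also be protonated before the iodine quench. The fallback sets out from ketone 6 and comes back at iodide 14; it forms the O1–C2 bond in place of O1–C8a.
- Commercial 2,4,6-trihydroxybenzaldehyde is protected twice (MOMCl, iPr2NEt, CH2Cl2; the hydrogen-bonded ortho hydroxyl stays free) to give 2-hydroxy-4,6-bis(methoxymethoxy)benzaldehyde F1.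
- Claisen–Schmidt condensation of F1 with 6 (KOH, EtOH) should give (E)-3-[2-hydroxy-4,6-bis(methoxymethoxy)phenyl]-1-[4-(methoxymethoxy)phenyl]prop-2-en-1-one F2.
- Hydrogenation (H2, Pd/C, Ph2S, EtOAc) gives 3-[2-hydroxy-4,6-bis(methoxymethoxy)phenyl]-1-[4-(methoxymethoxy)phenyl]propan-1-one F3.
- Transfer hydrogenation with RuCl(p-cymene)[(R,R)-TsDPEN] and HCO2H/Et3N gives (R)-3-[2-hydroxy-4,6-bis(methoxymethoxy)phenyl]-1-[4-(methoxymethoxy)phenyl]propan-1-ol F4.
- Mitsunobu cyclisation (PPh3, DIAD, THF, 0 °C) closes the pyran ring with inversion at the carbinol to give (2S)-5,7-bis(methoxymethoxy)-2-[4-(methoxymethoxy)phenyl]chroman F5.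
- Electrophilic iodination with NIS in DMF, which in 5,7-dialkoxyflavans favours the less hindered C8 over C6, then gives 14.

Step 10. The MOM ether ortho to the alkyne may be lost at 120 °C in the presence of divalent palladium; the freed C7 phenol would then add to the palladium-activated alkyne and close a 2-arylbenzofuran instead of the diketone. The fallback sets out from iodide 14 and ketone 6 and comes back at diketone 18; it also replaces step 9.
- Palladium-catalysed α-arylation of 6 with 14 (Pd2(dba)3, Xantphos, NaOtBu, toluene, 80 °C) should give the deoxybenzoin 2-[(2S)-5,7-bis(methoxymethoxy)-2-[4-(methoxymethoxy)phenyl]chroman-8-yl]-1-[4-(methoxymethoxy)phenyl]ethan-1-one F6.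
- Riley oxidation of its doubly activated methylene (SeO2, 1,4-dioxane, 90 °C) gives 18.

Step 11. In acidic methanol the freed C7 phenol may add to the distal ketone, and the cyclic hemiketal may be trapped as its methyl ketal. The C8 acyl group also makes the ring A oxygen a better leaving group, so the O1–C2 bond may ionise with loss of configuration at C2. The fallback sets out from iodide 14 and comes back at target 19; it moves the acetal cleavage to a stage without the diketone and ends with a base-catalysed ester cleavage.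
- 14 is deprotected (HCl, MeOH–THF, rt) to (2S)-2-(4-hydroxyphenyl)-8-iodochroman-5,7-diol F7.
- Acetylation (Ac2O, pyridine, DMAP) gives (2S)-2-(4-acetoxyphenyl)-8-iodochroman-5,7-diyl diacetate F8.
- Sonogashira coupling (Pd(PPh3)2Cl2, CuI, Et3N, DMF) with 4-ethynylphenyl acetate F9, made from 15 with Ac2O and pyridine, gives (2S)-2-(4-acetoxyphenyl)-8-[(4-acetoxyphenyl)ethynyl]chroman-5,7-diyl diacetate F10.
- Oxidation with PdCl2 in DMSO gives (2S)-2-(4-acetoxyphenyl)-8-[2-(4-acetoxyphenyl)-2-oxoacetyl]chroman-5,7-diyl diacetate F11.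
- Brief transesterification (K2CO3 cat., MeOH, 0 °C, then AcOH) releases 19 without acid.

**Further compounds**
F1 | step 7 | 2-hydroxy-4,6-bis(methoxymethoxy)benzaldehyde | O=Cc1c(O)cc(OCOC)cc1OCOC
F2 | step 7 | (E)-3-[2-hydroxy-4,6-bis(methoxymethoxy)phenyl]-1-[4-(methoxymethoxy)phenyl]prop-2-en-1-one | COCOc1ccc(cc1)C(=O)/C=C/c1c(O)cc(OCOC)cc1OCOC
F3 | step 7 | 3-[2-hydroxy-4,6-bis(methoxymethoxy)phenyl]-1-[4-(methoxymethoxy)phenyl]propan-1-one | COCOc1ccc(cc1)C(=O)CCc1c(O)cc(OCOC)cc1OCOC
F4 | step 7 | (R)-3-[2-hydroxy-4,6-bis(methoxymethoxy)phenyl]-1-[4-(methoxymethoxy)phenyl]propan-1-ol | O[C@@H](c1ccc(OCOC)cc1)CCc1c(O)cc(OCOC)cc1OCOC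
F5 | step 7 | (2S)-5,7-bis(methoxymethoxy)-2-[4-(methoxymethoxy)phenyl]chroman | COCOc1cc(OCOC)c2c(c1)O[C@H](c1ccc(OCOC)cc1)CC2
F6 | step 10 | 2-[(2S)-5,7-bis(methoxymethoxy)-2-[4-(methoxymethoxy)phenyl]chroman-8-yl]-1-[4-(methoxymethoxy)phenyl]ethan-1-one | COCOc1ccc(cc1)C(=O)Cc1c(OCOC)cc(OCOC)c2c1O[C@H](c1ccc(OCOC)cc1)CC2
F7 | step 11 | (2S)-2-(4-hydroxyphenyl)-8-iodochroman-5,7-diol | Oc1cc(O)c2c(c1I)O[C@H](c1ccc(O)cc1)CC2
F8 | step 11 | (2S)-2-(4-acetoxyphenyl)-8-iodochroman-5,7-diyl diacetate | CC(=O)Oc1cc(OC(C)=O)c2c(c1I)O[C@H](c1ccc(OC(C)=O)cc1)CC2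
F9 | step 11 | 4-ethynylphenyl acetate | CC(=O)Oc1ccc(cc1)C#C
F10 | step 11 | (2S)-2-(4-acetoxyphenyl)-8-[(4-acetoxyphenyl)ethynyl]chroman-5,7-diyl diacetate | CC(=O)Oc1ccc(cc1)C#Cc1c(OC(C)=O)cc(OC(C)=O)c2c1O[C@H](c1ccc(OC(C)=O)cc1)CC2
F11 | step 11 | (2S)-2-(4-acetoxyphenyl)-8-[2-(4-acetoxyphenyl)-2-oxoacetyl]chroman-5,7-diyl diacetate | CC(=O)Oc1ccc(cc1)C(=O)C(=O)c1c(OC(C)=O)cc(OC(C)=O)c2c1O[C@H](c1ccc(OC(C)=O)cc1)CC2
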